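**Retrosynthetic overview**
1. Lactone ring B (C1, O2, C3, C3a, C7a; phthalide numbering, side chain C1'–C14') is opened at the O2–C1 acyl bond to a C3 silyl ether and a C7a methyl ester; it is closed last.
2. The route rests on ring A (C3a, C4, C5, C6, C7, C7a): a resorcylate with oxygen on C5 and C7, the carboxyl carbon C1 on C7a and the carbinol carbon C3 on C3a. It is cut at C4–C3a and C7–C7a into 1,1-dimethoxy-3-(trimethylsilyloxy)buta-1,3-diene and a 4-silyloxy-2-ynoate (Diels–Alder, then loss of methanol).
3. The ynoate comes from catalytic asymmetric addition of methyl propiolate to a C15 keto aldehyde, which sets C3.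
4. C10' comes from (S)-1,2-epoxyhex-5-ene (hydrolytic kinetic resolution), opened by a C9 Grignard reagent; the C13' ketone comes from Wacker oxidation of the butenyl end.
5. Ring order: ring A (step 13), then lactone ring B (step 15); the diene is made from 1,1-dichloroethene in three steps.

Key step: step 13

Remark: the sense of asymmetric induction in steps 1 and 8 is assigned from the usual behaviour of these catalyst families and would be confirmed on the first batch (rotation of 2, Mosher esters of 13); the antipodal catalyst would be used if the opposite sense were found.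

**Route**

Step 1
Reactants: 1 rac-2-(but-3-en-1-yl)oxirane (racemic 1,2-epoxyhex-5-ene)
Product: 2 (S)-2-(but-3-en-1-yl)oxirane
Conditions: (S,S)-[N,N'-bis(3,5-di-tert-butylsalicylidene)cyclohexane-1,2-diaminato]Co(OAc) (trivalent cobalt, 0.5 mol%), H2O (0.55 equiv), neat, 0 °C → rt; distillation
Reagents that add atoms: none
Why: Jacobsen hydrolytic kinetic resolution, in which the (S,S)-catalyst should hydrolyse the (R)-epoxide much faster, so that the unreacted (S)-epoxide carrying the future C10' stereocentre is distilled away from the diol.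

Step 2
Reactants: 3 9-bromononan-1-ol
Product: 4 [(9-bromononyl)oxy](tert-butyl)dimethylsilane
Conditions: TBSCl, imidazole, DMF, 0 °C → rt
Reagents that add atoms: tert-butyldimethylsilyl chloride (TBSCl), CC(C)(C)[Si](C)(C)Cl
Why: Standard silylation of a primary alcohol, which masks the hydroxyl for Grignard formation.

Step 3
Reactants: 4 [(9-bromononyl)oxy](tert-butyl)dimethylsilane; 2 (S)-2-(but-3-en-1-yl)oxirane
Product: 6 (R)-15-[(tert-butyldimethylsilyl)oxy]pentadec-1-en-5-ol, via Grignard reagent 5 (not isolated)
Conditions: Mg, cat. I2, THF, 40 °C; then CuI (10 mol%), 2, THF, −40 → 0 °C; aqueous quench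
Reagents that add atoms: none
Why: Copper-catalysed SN2 opening of a terminal epoxide by a primary alkyl Grignard reagent takes place at the CH2 carbon, so the C–O stereocentre is untouched and (S)-2 should give the (R)-carbinol (the descriptor changes only because the ranking of the two carbon branches changes).

Step 4
Reactants: 6 (R)-15-[(tert-butyldimethylsilyl)oxy]pentadec-1-en-5-ol
Product: 7 (R)-15-[(tert-butyldimethylsilyl)oxy]pentadec-1-en-5-yl acetate
Conditions: Ac2O, pyridine, DMAP (cat.), CH2Cl2, rt
Reagents that add atoms: acetic anhydride, CC(=O)OC(C)=O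
Why: DMAP-catalysed acylation of the only free hydroxyl installs the C10' acetate with retention.

Step 5
Reactants: 7 (R)-15-[(tert-butyldimethylsilyl)oxy]pentadec-1-en-5-yl acetate
Product: 8 (R)-15-hydroxypentadec-1-en-5-yl acetate
Conditions: HF·pyridine, THF, 0 °C → rt
Reagents that add atoms: none
Why: Acidic fluoride cleaves the primary silyl ether without touching the acetate, which has no neighbouring hydroxyl to migrate to.

Step 6
Reactants: 8 (R)-15-hydroxypentadec-1-en-5-yl acetate
Product: 9 (R)-15-hydroxy-2-oxopentadecan-5-yl acetate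
Conditions: PdCl2 (10 mol%), CuCl, O2 (1 atm), DMF/H2O 7:1, rt
Reagents that add atoms: water, O
Why: Tsuji–Wacker oxidation, in which Markovnikov hydroxypalladation of the unhindered terminal alkene should give the methyl ketone, with the remote primary alcohol and the acetate tolerated.

Step 7
Reactants: 9 (R)-15-hydroxy-2-oxopentadecan-5-yl acetate
Product: 10 (R)-2,15-dioxopentadecan-5-yl acetate [(11R)-11-acetoxy-14-oxopentadecanal]
Conditions: Dess–Martin periodinane, CH2Cl2, 0 °C → rt
Reagents that add atoms: none
Why: Dess–Martin oxidation of the only alcohol stops cleanly at the aldehyde and leaves the ketone and acetate alone.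

Step 8
Reactants: 10 (R)-2,15-dioxopentadecan-5-yl acetate; 11 methyl propiolate
Product: 13 methyl (4S,14R)-14-acetoxy-4-hydroxy-17-oxooctadec-2-ynoate, via alkynylzinc reagent 12 (not isolated)
Conditions: 11 (4 equiv), ZnEt2 (4 equiv), (R)-BINOL (40 mol%), HMPA (2 equiv), CH2Cl2, rt, 16 h; then Ti(OiPr)4 (1 equiv), 1 h; then 10, rt
Reagents that add atoms: none
Why: Catalytic asymmetric alkynylzinc addition under BINOL–Ti(OiPr)4 control, a system established for alkyl propiolates and linear aliphatic aldehydes; the aldehyde reacts far faster than the methyl ketone, and the (R)-BINOL complex is expected to deliver the alkynyl group to the Re face to set the (4S) carbinol (future C3).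

Step 9
Reactants: 13 methyl (4S,14R)-14-acetoxy-4-hydroxy-17-oxooctadec-2-ynoate
Product: 14 methyl (4S,14R)-14-acetoxy-4-[(tert-butyldimethylsilyl)oxy]-17-oxooctadec-2-ynoate
Conditions: TBSCl, imidazole, DMF, 0 °C → rt
Reagents that add atoms: tert-butyldimethylsilyl chloride (TBSCl), CC(C)(C)[Si](C)(C)Cl
Why: Silylation under weakly basic imidazole conditions protects the propargylic alcohol without base-induced isomerization of the γ-hydroxy ynoate and without enolizing the ketone.

Step 10
Reactants: 15 1,1-dichloroethene
Product: 17 4,4-dichlorobut-3-en-2-one, via 4,4,4-trichlorobutan-2-one 16 (not isolated)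
Conditions: AcCl, AlCl3, CH2Cl2, 0 °C → rt; ice/HCl work-up; steam distillation
Reagents that add atoms: acetyl chloride, CC(=O)Cl
Why: Friedel–Crafts-type acylation of the alkene at its CH2 terminus gives the trichloro ketone, which should lose HCl on distillation to the conjugated dichlorovinyl ketone.

Step 11
Reactants: 17 4,4-dichlorobut-3-en-2-one
Product: 18 4,4-dimethoxybut-3-en-2-one
Conditions: NaOMe (2.1 equiv), MeOH, 0 °C → rt
Reagents that add atoms: sodium methoxide, [Na+].[O-]C
Why: Two successive addition–elimination (vinylogous acyl substitution) reactions of methoxide at the β-carbon replace both chlorides and give the acyl ketene acetal.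

Step 12
Reactants: 18 4,4-dimethoxybut-3-en-2-one
Product: 20 1,1-dimethoxy-3-(trimethylsilyloxy)buta-1,3-diene, via lithium dienolate 19 (not isolated)
Conditions: LDA (commercial solution), THF, −78 °C; then TMSCl, −78 °C → rt; non-aqueous work-up, distillation
Reagents that add atoms: chlorotrimethylsilane (TMSCl), C[Si](C)(C)Cl
Why: Kinetic deprotonation at the methyl group, the only enolizable position, followed by O-silylation gives the cross-conjugated silyloxy diene.

Step 13
Reactants: 14 methyl (4S,14R)-14-acetoxy-4-[(tert-butyldimethylsilyl)oxy]-17-oxooctadec-2-ynoate; 20 1,1-dimethoxy-3-(trimethylsilyloxy)buta-1,3-diene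
Product: 23 methyl 2-[(1S,11R)-11-acetoxy-1-[(tert-butyldimethylsilyl)oxy]-14-oxopentadecyl]-4-hydroxy-6-methoxybenzoate, via cyclohexadiene cycloadduct 21 (not isolated), via aryl trimethylsilyl ether 22 (not isolated)
Conditions: 20 (4 equiv, in two portions), toluene (concentrated), 120 °C, sealed tube, 24 h; then 0.1 M HCl, THF, 0 °C, 10 min
Reagents that add atoms: none
Why: This is a normal-electron-demand, asynchronous Diels–Alder reaction in which the CH2 terminus of diene 20, made the most nucleophilic carbon by both the 3-silyloxy group and the ketene acetal, bonds to the β-carbon of ynoate 14 (C4–C3a) while the acetal carbon bonds to the α-carbon (C7–C7a), giving 1,4-cyclohexadiene 21. 1,4-Elimination of methanol from the C7 ketal and the C4 methylene should then aromatize the ring to aryl silyl ether 22, whose labile O–Si bond is hydrolysed in the mild acidic work-up without loss of the benzylic TBS ether. The closest known reaction type is the benzannulation of 1,1-dialkoxy-3-silyloxybutadienes with acetylenic esters to resorcylate esters. Ring A is closed by the intermolecular [4+2] cycloaddition itself, both ring bonds forming in one step, and no new stereocentre is created. The selectivity needed is regiochemical, and it is secured by the matched polarization of the partners (nucleophilic diene CH2 against electrophilic ynoate β-carbon), which puts the ester between the methoxy-bearing carbon and the carbinol-bearing carbon. The C3 stereocentre has no acidic or ionizing pathway under neutral heating, and the side-chain acetate and ketone should be inert to the diene without a Lewis acid.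

Step 14
Reactants: 23 methyl 2-[(1S,11R)-11-acetoxy-1-[(tert-butyldimethylsilyl)oxy]-14-oxopentadecyl]-4-hydroxy-6-methoxybenzoate
Product: 24 methyl 2-[(1S,11R)-11-acetoxy-1-[(tert-butyldimethylsilyl)oxy]-14-oxopentadecyl]-4,6-dimethoxybenzoate
Conditions: MeI, K2CO3, acetone, 50 °C
Reagents that add atoms: iodomethane, CI
Why: Williamson O-methylation of the acidic C5 phenol (para to the ester); K2CO3 in acetone is too weak to enolize the ketone or cleave the acetate.

Step 15
Reactants: 24 methyl 2-[(1S,11R)-11-acetoxy-1-[(tert-butyldimethylsilyl)oxy]-14-oxopentadecyl]-4,6-dimethoxybenzoate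
Product: 26 (S)-3-[(R)-10-acetoxy-13-oxotetradecyl]-5,7-dimethoxyisobenzofuran-1(3H)-one, via hydroxy ester 25 (not isolated)
Conditions: HF·pyridine, THF, 0 °C → rt; lactonization completed with cat. TsOH·H2O, CH2Cl2, rt
Reagents that add atoms: none
Why: Fluoride desilylation frees the C3 hydroxyl, which should close ring B by 5-exo-trig lactonization onto the ortho methyl ester with loss of methanol; no bond to C3 is broken, so its configuration is retained.

**Compound list**
1 | rac-2-(but-3-en-1-yl)oxirane | C=CCCC1CO1 | starting material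
2 | (S)-2-(but-3-en-1-yl)oxirane | C=CCC[C@H]1CO1 | intermediate
3 | 9-bromononan-1-ol | OCCCCCCCCCBr | starting material
4 | [(9-bromononyl)oxy](tert-butyl)dimethylsilane | CC(C)(C)[Si](C)(C)OCCCCCCCCCBr | intermediate
5 | {9-[(tert-butyldimethylsilyl)oxy]nonyl}magnesium bromide | CC(C)(C)[Si](C)(C)OCCCCCCCCC[Mg]Br | intermediate (not isolated)
6 | (R)-15-[(tert-butyldimethylsilyl)oxy]pentadec-1-en-5-ol | C=CCC[C@H](O)CCCCCCCCCCO[Si](C)(C)C(C)(C)C | intermediate
7 | (R)-15-[(tert-butyldimethylsilyl)oxy]pentadec-1-en-5-yl acetate | C=CCC[C@H](OC(C)=O)CCCCCCCCCCO[Si](C)(C)C(C)(C)C | intermediate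
8 | (R)-15-hydroxypentadec-1-en-5-yl acetate | C=CCC[C@H](OC(C)=O)CCCCCCCCCCO | intermediate
9 | (R)-15-hydroxy-2-oxopentadecan-5-yl acetate | CC(=O)CC[C@H](OC(C)=O)CCCCCCCCCCO | intermediate
10 | (R)-2,15-dioxopentadecan-5-yl acetate | CC(=O)CC[C@H](OC(C)=O)CCCCCCCCCC=O | intermediate
11 | methyl propiolate | C#CC(=O)OC | starting material
12 | ethyl(3-methoxy-3-oxoprop-1-yn-1-yl)zinc | CC[Zn]C#CC(=O)OC | intermediate (not isolated)
13 | methyl (4S,14R)-14-acetoxy-4-hydroxy-17-oxooctadec-2-ynoate | COC(=O)C#C[C@H](CCCCCCCCC[C@H](CCC(C)=O)OC(C)=O)O | intermediate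
14 | methyl (4S,14R)-14-acetoxy-4-[(tert-butyldimethylsilyl)oxy]-17-oxooctadec-2-ynoate | COC(=O)C#C[C@H](CCCCCCCCC[C@H](CCC(C)=O)OC(C)=O)O[Si](C)(C)C(C)(C)C | intermediate
15 | 1,1-dichloroethene | C=C(Cl)Cl | starting material
16 | 4,4,4-trichlorobutan-2-one | CC(=O)CC(Cl)(Cl)Cl | intermediate (not isolated)
17 | 4,4-dichlorobut-3-en-2-one | CC(=O)C=C(Cl)Cl | intermediate
18 | 4,4-dimethoxybut-3-en-2-one | CC(=O)C=C(OC)OC | intermediate
19 | lithium 4,4-dimethoxybuta-1,3-dien-2-olate | [Li]OC(=C)C=C(OC)OC | intermediate (not isolated)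
20 | 1,1-dimethoxy-3-(trimethylsilyloxy)buta-1,3-diene | C=C(O[Si](C)(C)C)C=C(OC)OC | intermediate
21 | methyl 2-[(1S,11R)-11-acetoxy-1-[(tert-butyldimethylsilyl)oxy]-14-oxopentadecyl]-6,6-dimethoxy-4-(trimethylsilyloxy)cyclohexa-1,4-diene-1-carboxylate | COC(=O)C1=C([C@H](CCCCCCCCC[C@H](CCC(C)=O)OC(C)=O)O[Si](C)(C)C(C)(C)C)CC(O[Si](C)(C)C)=CC1(OC)OC | intermediate (not isolated)
22 | methyl 2-[(1S,11R)-11-acetoxy-1-[(tert-butyldimethylsilyl)oxy]-14-oxopentadecyl]-6-methoxy-4-(trimethylsilyloxy)benzoate | COC(=O)c1c(OC)cc(O[Si](C)(C)C)cc1[C@H](CCCCCCCCC[C@H](CCC(C)=O)OC(C)=O)O[Si](C)(C)C(C)(C)C | intermediate (not isolated)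
23 | methyl 2-[(1S,11R)-11-acetoxy-1-[(tert-butyldimethylsilyl)oxy]-14-oxopentadecyl]-4-hydroxy-6-methoxybenzoate | COC(=O)c1c(OC)cc(O)cc1[C@H](CCCCCCCCC[C@H](CCC(C)=O)OC(C)=O)O[Si](C)(C)C(C)(C)C | intermediate
24 | methyl 2-[(1S,11R)-11-acetoxy-1-[(tert-butyldimethylsilyl)oxy]-14-oxopentadecyl]-4,6-dimethoxybenzoate | COC(=O)c1c(OC)cc(OC)cc1[C@H](CCCCCCCCC[C@H](CCC(C)=O)OC(C)=O)O[Si](C)(C)C(C)(C)C | intermediate
25 | methyl 2-[(1S,11R)-11-acetoxy-1-hydroxy-14-oxopentadecyl]-4,6-dimethoxybenzoate | COC(=O)c1c(OC)cc(OC)cc1[C@H](CCCCCCCCC[C@H](CCC(C)=O)OC(C)=O)O | intermediate (not isolated)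
26 | (S)-3-[(R)-10-acetoxy-13-oxotetradecyl]-5,7-dimethoxyisobenzofuran-1(3H)-one | COc1cc(OC)c2c(c1)[C@H](CCCCCCCCC[C@H](CCC(C)=O)OC(C)=O)OC2=O | target

**Step count**
Total: 15 steps. Longest linear sequence: 11 steps (steps 2–9 and 13–15 from 9-bromononan-1-ol; the same length through step 1 from the racemic epoxide). The diene branch is steps 10–12.

**Steps most likely to fail**

Step 13. The cycloaddition may be too slow, because the ynoate is β-branched and activated by only one ester, so that thermal oligomerization and hydrolysis of the ketene-acetal diene consume it before the ynoate has reacted. The fallback sets out from aldehyde 10 and comes back at target 26; it brings ring A in preformed and adds the lactone carbonyl by carbonylation. Aldehyde 10 would be treated with 3,5-dimethoxyphenylmagnesium bromide (THF, −78 °C; the aldehyde reacts ahead of the methyl ketone and the acetate) to give (5R)-15-(3,5-dimethoxyphenyl)-15-hydroxy-2-oxopentadecan-5-yl acetate F1 as a mixture of C15 epimers. Dess–Martin oxidation would give the aryl ketone (R)-15-(3,5-dimethoxyphenyl)-2,15-dioxopentadecan-5-yl acetate F2. Noyori transfer hydrogenation with RuCl(p-cymene)[(S,S)-TsDPEN] in HCO2H/Et3N, which reduces aryl ketones far faster than dialkyl ketones, should give (5R,15S)-15-(3,5-dimethoxyphenyl)-15-hydroxy-2-oxopentadecan-5-yl acetate F3. NBS in MeCN at 0 °C should brominate the ring ortho to the side chain and para to a methoxy group, giving (5R,15S)-15-(2-bromo-3,5-dimethoxyphenyl)-15-hydroxy-2-oxopentadecan-5-yl acetate F4. Carbonylative lactonization (Pd(OAc)2, Xantphos, CO 1 atm, Et3N, toluene, 90 °C) would then close ring B and give 26.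

Step 8. Enantiofacial control may be insufficient, and ethyl transfer or self-aldol condensation of the unbranched aldehyde may compete under the zinc/titanium conditions. The fallback sets out from aldehyde 10 and comes back at 13; it sets the stereocentre by reduction instead of addition. Lithium methyl propiolate (from 11, LiHMDS, THF, −78 °C) would add to 10 to give methyl (4RS,14R)-14-acetoxy-4-hydroxy-17-oxooctadec-2-ynoate F5. Dess–Martin oxidation would give methyl (14R)-14-acetoxy-4,17-dioxooctadec-2-ynoate F6. Midland reduction with (S)-Alpine-Borane (B-isopinocampheyl-9-BBN from (−)-α-pinene; THF, rt), which reduces alkynyl ketones and leaves simple dialkyl ketones essentially untouched, should give 13.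

Step 6. Palladium-mediated alkene isomerization, partial anti-Markovnikov oxidation to the aldehyde, or oxidation of the free primary alcohol may erode the Wacker step. The fallback sets out from 8 and comes back at 10, bypassing 9. Mukaiyama hydration (Co(acac)2, divalent cobalt, PhSiH3, O2, i-PrOH/THF, rt) would give (5R)-2,15-dihydroxypentadecan-5-yl acetate F7 as a mixture of C2 epimers. Excess Dess–Martin periodinane would then oxidize both hydroxyls at once to keto aldehyde 10.

**Further compounds**
F1 | step 13 | (5R)-15-(3,5-dimethoxyphenyl)-15-hydroxy-2-oxopentadecan-5-yl acetate (C15 epimers) | CC(=O)CC[C@H](OC(C)=O)CCCCCCCCCC(O)c1cc(OC)cc(OC)c1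
F2 | step 13 | (R)-15-(3,5-dimethoxyphenyl)-2,15-dioxopentadecan-5-yl acetate | CC(=O)CC[C@H](OC(C)=O)CCCCCCCCCC(=O)c1cc(OC)cc(OC)c1
F3 | step 13 | (5R,15S)-15-(3,5-dimethoxyphenyl)-15-hydroxy-2-oxopentadecan-5-yl acetate | CC(=O)CC[C@H](OC(C)=O)CCCCCCCCC[C@H](O)c1cc(OC)cc(OC)c1
F4 | step 13 | (5R,15S)-15-(2-bromo-3,5-dimethoxyphenyl)-15-hydroxy-2-oxopentadecan-5-yl acetate | CC(=O)CC[C@H](OC(C)=O)CCCCCCCCC[C@H](O)c1cc(OC)cc(OC)c1Br
F5 | step 8 | methyl (4RS,14R)-14-acetoxy-4-hydroxy-17-oxooctadec-2-ynoate | COC(=O)C#CC(O)CCCCCCCCC[C@H](CCC(C)=O)OC(C)=O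
F6 | step 8 | methyl (14R)-14-acetoxy-4,17-dioxooctadec-2-ynoate | COC(=O)C#CC(=O)CCCCCCCCC[C@H](CCC(C)=O)OC(C)=O
F7 | step 6 | (5R)-2,15-dihydroxypentadecan-5-yl acetate (C2 epimers) | CC(O)CC[C@H](OC(C)=O)CCCCCCCCCCO
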